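Plan
- Retrosynthetic cuts, in order: the C15–O acetate; C8=C17 (olefination of a C8 ketone); C9–C11 (side chain onto an enone β-carbon, with a C7→C8 carbonyl shift); C4–C5 (closure of ring A); C9–C10 and C5–C6 (Robinson annulation for ring B).
- Forward: ring B is made first as an achiral 4,4-disubstituted cyclohexa-2,5-dienone from melonal and methyl vinyl ketone. Ring A is then closed onto it, and the C11–C15 chain is joined last by conjugate addition.
- Enabling feature: in ring B the quaternary C10 lies para to C7 and between the two CH carbons C5 and C9. With a carbonyl at C7, C5 and C9 are enantiotopic enone β-carbons, and the C1–C3 tether on C10 can deliver C4 to C5 only on its own face, which is the cis A/B fusion of the target.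
- Stereochemistry: C10, C5 and C4 arise together in the amine-catalysed reductive Michael cyclisation (catalyst control plus tether). C9 follows by substrate control (addition on the convex face of the cis-fused enone). C13 comes from commercial methyl hydrogen (R)-3-methylglutarate.

Key step: step 4

Remark: labdane numbering is used (C4 carries CH3 and CO2Me, C10 the angular CH3, C8 the exocyclic CH2); the target is the cis-fused A/B isomer with H-5, the C10 methyl and the ester carbon on one face.
Assumption: either enone arm can be favoured in step 4, with the arm chosen by the pseudoenantiomer of the primary amine (quinidine- or quinine-derived).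

Step 1
Reactants: 1 2,6-dimethylhept-5-enal (melonal, racemic); 2 but-3-en-2-one (methyl vinyl ketone)
Product: 4 4-methyl-4-(4-methylpent-3-en-1-yl)cyclohex-2-en-1-one (racemic), via Michael adduct 3 (not isolated)
Conditions: pyrrolidine (20 mol%), AcOH (20 mol%), THF, 25 °C; then KOH, MeOH, 60 °C
Reagents that add atoms: none
Why: Robinson annulation, in which enamine-mediated Michael addition of the α-branched aldehyde to the enone gives keto aldehyde 3 and base-mediated intramolecular aldol condensation then gives the 4,4-disubstituted cyclohexenone; the quaternary carbon (future C10) forms as a racemate, which does not matter because step 2 makes it non-stereogenic.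

Step 2
Reactants: 4 4-methyl-4-(4-methylpent-3-en-1-yl)cyclohex-2-en-1-one
Product: 5 4-methyl-4-(4-methylpent-3-en-1-yl)cyclohexa-2,5-dien-1-one
Conditions: IBX (2.5 equiv), DMSO, 75 °C
Reagents that add atoms: none
Why: IBX dehydrogenation of the enone through its enol should install the second conjugated double bond (only the C8/C9 side carries removable hydrogens) and give the achiral cross-conjugated dienone, the isolated trisubstituted alkene being inert to IBX.

Step 3
Reactants: 5 4-methyl-4-(4-methylpent-3-en-1-yl)cyclohexa-2,5-dien-1-one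
Product: 7 (2E)-2-methyl-5-(1-methyl-4-oxocyclohexa-2,5-dien-1-yl)pent-2-enal, via allylic alcohol 6 (not isolated)
Conditions: SeO2 (0.3 equiv), tBuOOH (3 equiv), salicylic acid (10 mol%), CH2Cl2, 25 °C; then MnO2, CH2Cl2, 25 °C
Reagents that add atoms: tert-butyl hydroperoxide (CC(C)(C)OO)
Why: SeO2-catalysed allylic oxidation (ene reaction followed by [2,3]-shift) is selective for the E-methyl group of a prenyl terminus and MnO2 oxidises the resulting allylic alcohol, so the E-enal should form, while the dienone has neither an enolisable nor an allylic C–H bond.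

Step 4
Reactants: 7 (2E)-2-methyl-5-(1-methyl-4-oxocyclohexa-2,5-dien-1-yl)pent-2-enal
Product: 9 (1S,4aR,8aS)-1,4a-dimethyl-7-oxo-1,2,3,4,4a,7,8,8a-octahydronaphthalene-1-carbaldehyde (cis-fused; H-8a, the 4a-methyl and the formyl group on one face), via saturated aldehyde 8 (not isolated)
Conditions: 9-amino-9-deoxy-epi-quinidine or 9-amino-9-deoxy-epi-quinine (20 mol%, the pseudoenantiomer that gives the 1S,4aR,8aS aldehyde), CF3CO2H (40 mol%), Hantzsch ester (1.1 equiv), 1,4-dioxane, 40 °C
Reagents that add atoms: none
Why: Proposed new method: the primary ammonium salt condenses with the α-branched enal to an iminium ion, the Hantzsch ester delivers hydride to C3, and the resulting trisubstituted enamine (the catalyst-bound form of 8) adds through C4 to C5, the β-carbon of one of the two enantiotopic enone arms, before hydrolysis releases 9 and the amine. The closest known reaction types are the amine-catalysed iminium-reduction/enamine-Michael cyclisation of enal-enones with Hantzsch esters, the amine-catalysed desymmetrising Michael cyclisation of aldehydes onto 4,4-disubstituted cyclohexadienones, and primary-amine catalysis of α-branched aldehydes for quaternary centres; only their combination on one substrate is new. Ring A closes in a 6-exo-trig Michael mode. C10 and C5 are set together by the catalyst's choice of enone arm, and because the three-carbon tether can reach C5 only on the face of ring B on which it stands, the new C4–C5 bond is cis to C1 and H-5 ends up syn to the C10 methyl (cis A/B fusion). C4 is expected to form with the bulky iminium-bearing carbon pointing away from ring B (anti to the quaternary C10) and the small methyl group inside, which places the formyl group on the face of H-5. The step needs chemoselective hydride transfer to the enal (only the aldehyde forms an iminium ion readily, the hindered dienone carbonyl does not), arm selectivity (from the chiral amine) and formyl-outside selectivity at C4 (from the steric demand of the amine residue).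

Step 5
Reactants: 9 (1S,4aR,8aS)-1,4a-dimethyl-7-oxo-1,2,3,4,4a,7,8,8a-octahydronaphthalene-1-carbaldehyde
Product: 10 (1S,4aR,8aS)-1,4a-dimethyl-7-oxo-1,2,3,4,4a,7,8,8a-octahydronaphthalene-1-carboxylic acid
Conditions: NaClO2, NaH2PO4, 2-methylbut-2-ene, tBuOH/H2O, 25 °C
Reagents that add atoms: sodium chlorite ([Na+].[O-]Cl=O)
Why: Pinnick oxidation should convert the hindered, non-enolisable aldehyde into the acid without touching the enone, the alkene scavenger removing hypochlorous acid.

Step 6
Reactants: 10 (1S,4aR,8aS)-1,4a-dimethyl-7-oxo-1,2,3,4,4a,7,8,8a-octahydronaphthalene-1-carboxylic acid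
Product: 11 methyl (1S,4aR,8aS)-1,4a-dimethyl-7-oxo-1,2,3,4,4a,7,8,8a-octahydronaphthalene-1-carboxylate
Conditions: MeI, K2CO3, DMF, 25 °C
Reagents that add atoms: iodomethane (CI)
Why: SN2 O-alkylation of the carboxylate is insensitive to the steric hindrance at the quaternary α-carbon, and the weak base does not enolise the enone.

Step 7
Reactants: 12 (3R)-5-methoxy-3-methyl-5-oxopentanoic acid (methyl hydrogen (R)-3-methylglutarate)
Product: 13 methyl (3R)-5-hydroxy-3-methylpentanoate
Conditions: BH3·SMe2, THF, 0 → 25 °C
Reagents that add atoms: none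
Why: borane reduces the free carboxylic acid chemoselectively in the presence of the methyl ester (via the acyloxyborane), which differentiates the two ends of the chain without touching the stereocentre (future C13).

Step 8
Reactants: 13 methyl (3R)-5-hydroxy-3-methylpentanoate
Product: 14 methyl (3R)-5-[(tert-butyldimethylsilyl)oxy]-3-methylpentanoate
Conditions: tBuMe2SiCl, imidazole, DMF, 25 °C
Reagents that add atoms: tert-butyldimethylsilyl chloride (CC(C)(C)[Si](C)(C)Cl)
Why: standard silylation of the primary alcohol, carried out at once to prevent lactonisation of the hydroxy ester.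

Step 9
Reactants: 14 methyl (3R)-5-[(tert-butyldimethylsilyl)oxy]-3-methylpentanoate
Product: 15 (3S)-5-[(tert-butyldimethylsilyl)oxy]-3-methylpentan-1-ol
Conditions: LiAlH4, THF, 0 °C
Reagents that add atoms: none
Why: hydride reduction of the ester to the primary alcohol leaves the silyl ether intact (the descriptor changes only because the priorities change).

Step 10
Reactants: 15 (3S)-5-[(tert-butyldimethylsilyl)oxy]-3-methylpentan-1-ol
Product: 16 tert-butyl{[(3R)-5-iodo-3-methylpentyl]oxy}dimethylsilane
Conditions: I2, PPh3, imidazole, CH2Cl2, 0 °C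
Reagents that add atoms: iodine (II)
Why: Appel-type iodination of the primary alcohol through the alkoxyphosphonium ion proceeds by SN2 displacement at the CH2 carbon, remote from the stereocentre.

Step 11
Reactants: 11 methyl (1S,4aR,8aS)-1,4a-dimethyl-7-oxo-1,2,3,4,4a,7,8,8a-octahydronaphthalene-1-carboxylate; 16 tert-butyl{[(3R)-5-iodo-3-methylpentyl]oxy}dimethylsilane
Product: 19 methyl (1S,4aR,5S,8aS)-5-{(3S)-5-[(tert-butyldimethylsilyl)oxy]-3-methylpentyl}-1,4a-dimethyl-7-{[(trifluoromethyl)sulfonyl]oxy}-1,2,3,4,4a,5,8,8a-octahydronaphthalene-1-carboxylate, via Grignard reagent 17 (not isolated), via magnesium enolate 18 (not isolated)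
Conditions: 16, Mg, THF, 25 °C; CuBr·SMe2 (10 mol%), LiCl, 11, THF, −40 °C; then N-(5-chloropyridin-2-yl)triflimide, −40 → 0 °C
Reagents that add atoms: N-(5-chloropyridin-2-yl)-1,1,1-trifluoro-N-[(trifluoromethyl)sulfonyl]methanesulfonamide (O=S(=O)(N(c1ccc(Cl)cn1)S(=O)(=O)C(F)(F)F)C(F)(F)F)
Why: copper-catalysed 1,4-addition of the Grignard reagent to the enone followed by O-sulfonylation of the regiodefined enolate, in which the alkyl group should enter C9 on the convex β-face, anti to the pseudo-axial C1 of ring A and therefore cis to the C10 methyl.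

Step 12
Reactants: 19 methyl (1S,4aR,5S,8aS)-5-{(3S)-5-[(tert-butyldimethylsilyl)oxy]-3-methylpentyl}-1,4a-dimethyl-7-{[(trifluoromethyl)sulfonyl]oxy}-1,2,3,4,4a,5,8,8a-octahydronaphthalene-1-carboxylate
Product: 22 methyl (1S,4aS,5R,8aS)-5-[(3S)-5-hydroxy-3-methylpentyl]-1,4a-dimethyl-6-oxodecahydronaphthalene-1-carboxylate, via morpholine enamine 20 (not isolated), via silyl ether ketone 21 (not isolated)
Conditions: Pd(OAc)2 (10 mol%), P(2-furyl)3 (25 mol%), N-methylbicyclo[2.2.1]hept-2-ene-2-carboxamide (50 mol%), morpholin-4-yl benzoate, iPrOH, Cs2CO3, 1,4-dioxane, 100 °C; then 2 M HCl, THF, 25 °C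
Reagents that add atoms: water (O)
Why: Catellani-type palladium/norbornene amination of the vinylic C8–H with ipso-hydrogenation at C7 turns the alkenyl triflate into the transposed enamine (carbonyl 1,2-transposition), and aqueous acid then hydrolyses the enamine to the C8 ketone and removes the silyl ether, C9 not being involved in any bond change.

Step 13
Reactants: 22 methyl (1S,4aS,5R,8aS)-5-[(3S)-5-hydroxy-3-methylpentyl]-1,4a-dimethyl-6-oxodecahydronaphthalene-1-carboxylate
Product: 23 methyl (1S,4aR,5S,8aS)-5-[(3S)-5-hydroxy-3-methylpentyl]-1,4a-dimethyl-6-methylidenedecahydronaphthalene-1-carboxylate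
Conditions: Ph3PCH3Br, KOtBu (excess), THF, 0 → 50 °C
Reagents that add atoms: methyltriphenylphosphonium bromide (C[P+](c1ccccc1)(c1ccccc1)c1ccccc1.[Br-])
Why: Wittig methylenation of the C8 ketone, the standard way to the 8(17)-exocyclic alkene of labdanes, should tolerate the hindered C19 ester and the alkoxide of the free alcohol, and the hindered C9–H is not expected to be removed by the ylide.

Step 14
Reactants: 23 methyl (1S,4aR,5S,8aS)-5-[(3S)-5-hydroxy-3-methylpentyl]-1,4a-dimethyl-6-methylidenedecahydronaphthalene-1-carboxylate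
Product: 24 methyl (1S,4aR,5S,8aS)-5-[(3S)-5-acetoxy-3-methylpentyl]-1,4a-dimethyl-6-methylidenedecahydronaphthalene-1-carboxylate (target)
Conditions: Ac2O, pyridine, DMAP (cat.), CH2Cl2, 25 °C
Reagents that add atoms: acetic anhydride (CC(=O)OC(C)=O)
Why: DMAP-catalysed acylation of the primary alcohol under non-acidic conditions leaves the exocyclic alkene and all stereocentres untouched.

Compound list
1 | 2,6-dimethylhept-5-enal (melonal, racemic) | CC(C)=CCCC(C)C=O | starting material
2 | but-3-en-2-one (methyl vinyl ketone) | CC(=O)C=C | starting material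
3 | 2-methyl-2-(4-methylpent-3-en-1-yl)-5-oxohexanal (racemic) | O=CC(C)(CCC=C(C)C)CCC(C)=O | intermediate
4 | 4-methyl-4-(4-methylpent-3-en-1-yl)cyclohex-2-en-1-one (racemic) | CC(C)=CCCC1(C)CCC(=O)C=C1 | intermediate
5 | 4-methyl-4-(4-methylpent-3-en-1-yl)cyclohexa-2,5-dien-1-one | CC(C)=CCCC1(C)C=CC(=O)C=C1 | intermediate
6 | 4-[(3E)-5-hydroxy-4-methylpent-3-en-1-yl]-4-methylcyclohexa-2,5-dien-1-one | OC/C(C)=C/CCC1(C)C=CC(=O)C=C1 | intermediate
7 | (2E)-2-methyl-5-(1-methyl-4-oxocyclohexa-2,5-dien-1-yl)pent-2-enal | O=C/C(C)=C/CCC1(C)C=CC(=O)C=C1 | intermediate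
8 | 2-methyl-5-(1-methyl-4-oxocyclohexa-2,5-dien-1-yl)pentanal (engaged as its enamine) | O=CC(C)CCCC1(C)C=CC(=O)C=C1 | intermediate
9 | (1S,4aR,8aS)-1,4a-dimethyl-7-oxo-1,2,3,4,4a,7,8,8a-octahydronaphthalene-1-carbaldehyde | O=C1C[C@H]2[C@](C)(CCC[C@]2(C)C=O)C=C1 | intermediate
10 | (1S,4aR,8aS)-1,4a-dimethyl-7-oxo-1,2,3,4,4a,7,8,8a-octahydronaphthalene-1-carboxylic acid | O=C1C[C@H]2[C@](C)(CCC[C@]2(C)C(=O)O)C=C1 | intermediate
11 | methyl (1S,4aR,8aS)-1,4a-dimethyl-7-oxo-1,2,3,4,4a,7,8,8a-octahydronaphthalene-1-carboxylate | O=C1C[C@H]2[C@](C)(CCC[C@]2(C)C(=O)OC)C=C1 | intermediate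
12 | (3R)-5-methoxy-3-methyl-5-oxopentanoic acid | COC(=O)C[C@H](C)CC(=O)O | starting material
13 | methyl (3R)-5-hydroxy-3-methylpentanoate | COC(=O)C[C@H](C)CCO | intermediate
14 | methyl (3R)-5-[(tert-butyldimethylsilyl)oxy]-3-methylpentanoate | COC(=O)C[C@H](C)CCO[Si](C)(C)C(C)(C)C | intermediate
15 | (3S)-5-[(tert-butyldimethylsilyl)oxy]-3-methylpentan-1-ol | OCC[C@H](C)CCO[Si](C)(C)C(C)(C)C | intermediate
16 | tert-butyl{[(3R)-5-iodo-3-methylpentyl]oxy}dimethylsilane | ICC[C@H](C)CCO[Si](C)(C)C(C)(C)C | intermediate
17 | {(3R)-5-[(tert-butyldimethylsilyl)oxy]-3-methylpentyl}magnesium iodide | I[Mg]CC[C@H](C)CCO[Si](C)(C)C(C)(C)C | intermediate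
18 | iodomagnesium enolate of the C9-alkylated C7 ketone (C7=C8 enolate) | C1=C(O[Mg]I)C[C@H]2[C@](C)(CCC[C@]2(C)C(=O)OC)[C@H]1CC[C@H](C)CCO[Si](C)(C)C(C)(C)C | intermediate
19 | methyl (1S,4aR,5S,8aS)-5-{(3S)-5-[(tert-butyldimethylsilyl)oxy]-3-methylpentyl}-1,4a-dimethyl-7-{[(trifluoromethyl)sulfonyl]oxy}-1,2,3,4,4a,5,8,8a-octahydronaphthalene-1-carboxylate | C1=C(OS(=O)(=O)C(F)(F)F)C[C@H]2[C@](C)(CCC[C@]2(C)C(=O)OC)[C@H]1CC[C@H](C)CCO[Si](C)(C)C(C)(C)C | intermediate
20 | C8 morpholine enamine (C7=C8) of silyl ether ketone 21 | C1(N3CCOCC3)=CC[C@H]2[C@](C)(CCC[C@]2(C)C(=O)OC)[C@H]1CC[C@H](C)CCO[Si](C)(C)C(C)(C)C | intermediate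
21 | methyl (1S,4aS,5R,8aS)-5-{(3S)-5-[(tert-butyldimethylsilyl)oxy]-3-methylpentyl}-1,4a-dimethyl-6-oxodecahydronaphthalene-1-carboxylate | O=C1CC[C@H]2[C@](C)(CCC[C@]2(C)C(=O)OC)[C@H]1CC[C@H](C)CCO[Si](C)(C)C(C)(C)C | intermediate
22 | methyl (1S,4aS,5R,8aS)-5-[(3S)-5-hydroxy-3-methylpentyl]-1,4a-dimethyl-6-oxodecahydronaphthalene-1-carboxylate | O=C1CC[C@H]2[C@](C)(CCC[C@]2(C)C(=O)OC)[C@H]1CC[C@H](C)CCO | intermediate
23 | methyl (1S,4aR,5S,8aS)-5-[(3S)-5-hydroxy-3-methylpentyl]-1,4a-dimethyl-6-methylidenedecahydronaphthalene-1-carboxylate | C=C1CC[C@H]2[C@](C)(CCC[C@]2(C)C(=O)OC)[C@H]1CC[C@H](C)CCO | intermediate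
24 | methyl (1S,4aR,5S,8aS)-5-[(3S)-5-acetoxy-3-methylpentyl]-1,4a-dimethyl-6-methylidenedecahydronaphthalene-1-carboxylate | C=C1CC[C@H]2[C@](C)(CCC[C@]2(C)C(=O)OC)[C@H]1CC[C@H](C)CCOC(C)=O | target

Total step count: 14. Longest linear sequence: 10 steps (steps 1–6 and 11–14).

Steps most likely to fail

1. Step 4. Iminium formation from the α,β-disubstituted enal may be slow, hydride may go to the dienone instead, the enantiotopic enone arms may be poorly differentiated, and above all the inside/outside placement of the formyl-bearing enamine carbon during ring closure may invert and give the C4 epimer. Fallback (auxiliary-controlled metallated hydrazone chemistry instead of amine catalysis): step 3 is stopped before the MnO2 stage and allylic alcohol 6 is isolated. Isomerisation of the allylic alcohol with [Ir(cod)(PCy3)(py)]PF6 (activated with H2, then degassed, THF) should give saturated aldehyde 8, which does not cyclise in the absence of an amine. Condensation with (S)-1-amino-2-(methoxymethyl)pyrrolidine gives SAMP hydrazone F1. Deprotonation with LiN(iPr)2 at −78 °C and intramolecular Michael addition of the aza-enolate to the dienone under auxiliary control should give bicyclic hydrazone F2 (the enantiomeric auxiliary is used if the sense is wrong). Cleavage with aqueous oxalic acid returns aldehyde 9.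

2. Step 12. Palladation and amination of the vinylic C8–H next to the substituted C9 may fail for steric reasons, the triflate may simply be reduced, and enolisation toward C9 during enamine hydrolysis may erode the C9 configuration. Fallback (α-methylenation and allylic hydrogenolysis, with no C8 ketone): setting out from enone 11, copper-catalysed addition of Grignard reagent 17 with trapping of the enolate by dimethyl(methylidene)ammonium iodide gives β-amino ketone F3. N-Methylation (MeI) and elimination (NaHCO3) give α-methylene ketone F4. Luche reduction (NaBH4, CeCl3, MeOH) gives allylic alcohol F5, and ClCO2Me/pyridine gives allylic methyl carbonate F6. Hydrogenolysis with Pd(OAc)2, PBu3 and HCO2NH4 (a zerovalent palladium allyl complex, hydride delivered to the more substituted allyl terminus C7) should give exocyclic alkene silyl ether F7. Bu4NF returns methylene alcohol 23.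

3. Step 11. Transfer of the functionalised alkyl group to the neopentyl-type β-carbon C9 may be sluggish, with competing 1,2-addition or enolisation and incomplete O-sulfonylation of the magnesium enolate. Fallback (radical instead of organocopper addition): from enone 11 and iodide 16, tin-free radical conjugate addition with (Me3Si)3SiH and AIBN in toluene at 80 °C should give C9-alkylated ketone F8, again by attack on the convex face. Kinetic deprotonation on the less hindered C8 side with KN(SiMe3)2 and trapping with PhNTf2 at −78 °C rejoins the route at triflate 19.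

Further compounds
F1 | step 4 | SAMP hydrazone of 2-methyl-5-(1-methyl-4-oxocyclohexa-2,5-dien-1-yl)pentanal (mixture at the α-carbon) | COC[C@@H]1CCCN1/N=C/C(C)CCCC2(C)C=CC(=O)C=C2
F2 | step 4 | SAMP hydrazone of aldehyde 9 | O=C1C[C@H]2[C@](C)(CCC[C@]2(C)/C=N/N3CCC[C@H]3COC)C=C1
F3 | step 12 | methyl 9-alkylated 8-[(dimethylamino)methyl]-7-oxo bicyclic ester (silyl ether; mixture at C8) | C1(CN(C)C)C(=O)C[C@H]2[C@](C)(CCC[C@]2(C)C(=O)OC)[C@H]1CC[C@H](C)CCO[Si](C)(C)C(C)(C)C
F4 | step 12 | methyl 9-alkylated 8-methylidene-7-oxo bicyclic ester (silyl ether) | C=C1C(=O)C[C@H]2[C@](C)(CCC[C@]2(C)C(=O)OC)[C@H]1CC[C@H](C)CCO[Si](C)(C)C(C)(C)C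
F5 | step 12 | methyl 9-alkylated 7-hydroxy-8-methylidene bicyclic ester (silyl ether; mixture at C7) | C=C1C(O)C[C@H]2[C@](C)(CCC[C@]2(C)C(=O)OC)[C@H]1CC[C@H](C)CCO[Si](C)(C)C(C)(C)C
F6 | step 12 | methyl carbonate of allylic alcohol F5 | C=C1C(OC(=O)OC)C[C@H]2[C@](C)(CCC[C@]2(C)C(=O)OC)[C@H]1CC[C@H](C)CCO[Si](C)(C)C(C)(C)C
F7 | step 12 | tert-butyldimethylsilyl ether of methylene alcohol 23 | C=C1CC[C@H]2[C@](C)(CCC[C@]2(C)C(=O)OC)[C@H]1CC[C@H](C)CCO[Si](C)(C)C(C)(C)C
F8 | step 11 | methyl 9-alkylated 7-oxo bicyclic ester (silyl ether) | C1C(=O)C[C@H]2[C@](C)(CCC[C@]2(C)C(=O)OC)[C@H]1CC[C@H](C)CCO[Si](C)(C)C(C)(C)C
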